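## Retrosynthetic overview

- C3 carbinol: ketoreductase reduction of the α-bromo ketone; that ketone comes from a trans-bromohydrin allylic alcohol by hydroxyl-directed hydrogenation (sets C1) and re-oxidation.
- The allylic bromohydrin comes from the α'-bromo enone by a ketoreductase dynamic reductive kinetic resolution (sets C3 and C4); the enone comes from the spiro ketone by dehydrogenation, MeLi addition and oxidative 1,3-transposition.
- Ring-B trans Br/Cl: bromoetherification from a C1 hydroxyl across the ring-B alkene, then C–O to C–Cl exchange with retention.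
- Spiro centre and ring B: catalytic asymmetric Diels–Alder of isoprene with an exo-methylene ketone (first stereocentre). Ring A is present from the start (2,3-dimethylcyclohexenone); ring B is formed second.

## Assumptions

- Labels: spiro compounds are named with the target's atom labels (ring A: C1 = CHMe, C2, C3 = CHOH, C4 = CHBr, C5 = CMe2; C6 = spiro; ring B: C7, C8, C9 = CClMe, C10 = CHBr, C11), which are not always the lowest IUPAC locants; "both C1 epimers" or "both C4 epimers" means an unassigned mixture at that one centre.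
- Catalyst and enzymes: the IDPi acid is the imidodiphosphorimidate built from two 3,3'-bis[3,5-bis(trifluoromethyl)phenyl]-BINOL units with an N-triflyl group on each phosphorus, used in the antipode that gives the (6R)-adduct; the (3S)- and (3R)-selective ketoreductases are picked from commercial NADPH-dependent panels by screening.
- Descriptor note: the C6 descriptor changes from R to S once C4 carries bromine, only through a CIP priority switch; the spiro centre itself is never touched.

## Route

Step 1
Reactants: 1 2,3-dimethylcyclohex-2-en-1-one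
Product: 2 trimethyl[(2,3,3-trimethylcyclohex-1-en-1-yl)oxy]silane
Conditions: MeMgBr, CuBr·SMe2 (10 mol %), Me3SiCl, THF/DMPU, −40 → 0 °C
Reagents that add atoms: methylmagnesium bromide, C[Mg]Br; chlorotrimethylsilane, C[Si](C)(C)Cl
Why: Copper-catalysed conjugate addition with in situ silylation builds the gem-dimethyl carbon and traps the regiodefined tetrasubstituted enolate, and every species is achiral.

Step 2
Reactants: 2 trimethyl[(2,3,3-trimethylcyclohex-1-en-1-yl)oxy]silane
Product: 3 3,3-dimethyl-2-methylidenecyclohexan-1-one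
Conditions: Pd(OAc)2 (1.05 equiv), MeCN, 23 °C
Reagents that add atoms: none
Why: Saegusa–Ito oxidation, in which the palladium enolate can only β-hydride-eliminate into the C2 methyl group because C3 is quaternary, so the exocyclic enone is the only product.

Step 3
Reactants: 3 3,3-dimethyl-2-methylidenecyclohexan-1-one; 4 isoprene (2-methylbuta-1,3-diene)
Product: 5 (6R)-5,5,9-trimethylspiro[5.5]undec-9-en-1-one
Conditions: the appropriate IDPi acid enantiomer (3 mol %), isoprene (5 equiv), CHCl3, −40 °C
Reagents that add atoms: none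
Why: Brønsted-acid-catalysed asymmetric Diels–Alder reaction in which the protonated exo-enone adds isoprene with para regiochemistry inside the confined chiral anion, which selects one enone face and so sets the spiro centre C6 (R) while closing ring B.

Step 4
Reactants: 5 (6R)-5,5,9-trimethylspiro[5.5]undec-9-en-1-one
Product: 6 (6R)-5,5,9-trimethylspiro[5.5]undec-9-en-1-ol (both C1 epimers)
Conditions: NaBH4, MeOH, 0 → 23 °C
Reagents that add atoms: none
Why: Borohydride carbonyl reduction supplies the tethering hydroxyl, whose configuration is irrelevant because C1 returns to a ketone in step 7.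

Step 5
Reactants: 6 (6R)-5,5,9-trimethylspiro[5.5]undec-9-en-1-ol (both C1 epimers)
Product: 7 (6R,9S,10S)-10-bromo-1,9-epoxy-5,5,9-trimethylspiro[5.5]undecane (both C1 epimers)
Conditions: N-bromosuccinimide, CH2Cl2, 0 °C, dark
Reagents that add atoms: N-bromosuccinimide, O=C1CCC(=O)N1Br
Why: Intramolecular bromoetherification (the α-terpineol to 2-bromo-1,8-cineole type) in which the C1 hydroxyl closes on the tertiary C9 from its own face and bromine enters C10 from the opposite face, so C9 (S) and C10 (S) are set relative to the spiro centre whatever the C1 configuration.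

Step 6
Reactants: 7 (6R,9S,10S)-10-bromo-1,9-epoxy-5,5,9-trimethylspiro[5.5]undecane (both C1 epimers)
Product: 8 (6R,9S,10S)-10-bromo-9-chloro-5,5,9-trimethylspiro[5.5]undecan-1-ol (both C1 epimers)
Conditions: BCl3 (1.2 equiv), CH2Cl2, −78 → −20 °C; then H2O
Reagents that add atoms: boron trichloride, ClB(Cl)Cl
Why: Lewis-acid ether cleavage in which the tertiary C9–O bond ionises with anchimeric help from the anti C10 bromine (bromonium ion) and chloride reopens it at C9 anti to bromine, so chlorine replaces oxygen with retention and the trans Br/Cl pair keeps the configuration fixed in step 5.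

Step 7
Reactants: 8 (6R,9S,10S)-10-bromo-9-chloro-5,5,9-trimethylspiro[5.5]undecan-1-ol (both C1 epimers)
Product: 9 (6R,9S,10S)-10-bromo-9-chloro-5,5,9-trimethylspiro[5.5]undecan-1-one
Conditions: Dess–Martin periodinane, NaHCO3, CH2Cl2, 23 °C
Reagents that add atoms: none
Why: Dess–Martin oxidation converges both C1 epimers to one ketone under neutral conditions that leave the halides alone.

Step 8
Reactants: 9 (6R,9S,10S)-10-bromo-9-chloro-5,5,9-trimethylspiro[5.5]undecan-1-one
Product: 11 (6R,9S,10S)-10-bromo-9-chloro-5,5,9-trimethylspiro[5.5]undec-2-en-1-one, via trimethylsilyl enol ether 10 (not isolated)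
Conditions: LiN(i-Pr)2, Me3SiCl, THF, −78 °C; then Pd(OAc)2 (1.05 equiv), MeCN, 23 °C
Reagents that add atoms: none
Why: Saegusa–Ito dehydrogenation, in which only C2 can enolise (C6 is quaternary) and the palladium enolate β-hydride-eliminates to the 2-en-1-one.

Step 9
Reactants: 11 (6R,9S,10S)-10-bromo-9-chloro-5,5,9-trimethylspiro[5.5]undec-2-en-1-one
Product: 12 (6R,9S,10S)-10-bromo-9-chloro-1,5,5,9-tetramethylspiro[5.5]undec-2-en-1-ol (both C1 epimers)
Conditions: MeLi, CeCl3, THF, −78 °C
Reagents that add atoms: methyllithium, [Li]C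
Why: Organocerium (Imamoto) 1,2-addition, in which the non-basic methylcerium reagent adds to the hindered enone carbonyl without enolisation or attack on the alkyl halides, and the new carbinol centre is erased in step 10.

Step 10
Reactants: 12 (6R,9S,10S)-10-bromo-9-chloro-1,5,5,9-tetramethylspiro[5.5]undec-2-en-1-ol (both C1 epimers)
Product: 13 (6R,9S,10S)-10-bromo-9-chloro-1,5,5,9-tetramethylspiro[5.5]undec-1-en-3-one
Conditions: pyridinium chlorochromate [C5H5NH][CrO3Cl], 4 Å sieves, CH2Cl2, 23 °C
Reagents that add atoms: pyridinium chlorochromate, [O-][Cr](=O)(=O)Cl.c1cc[nH+]cc1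
Why: Babler–Dauben oxidative 1,3-transposition, in which the tertiary allylic chromate ester undergoes a [3,3] shift to C3 and is oxidised there to the β-methyl enone.

Step 11
Reactants: 13 (6R,9S,10S)-10-bromo-9-chloro-1,5,5,9-tetramethylspiro[5.5]undec-1-en-3-one
Product: 15 (6S,9S,10S)-4,10-dibromo-9-chloro-1,5,5,9-tetramethylspiro[5.5]undec-1-en-3-one (both C4 epimers), via dienol trimethylsilyl ether 14 (not isolated)
Conditions: LiN(i-Pr)2, Me3SiCl, THF, −78 °C; then N-bromosuccinimide, THF, −78 °C
Reagents that add atoms: N-bromosuccinimide, O=C1CCC(=O)N1Br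
Why: Kinetic α'-deprotonation (as for isophorone) gives the cross-conjugated dienol silane, which N-bromosuccinimide brominates at C4, the only enolisable α-position, leaving the C4 epimers to be sorted in step 12.

Step 12
Reactants: 15 (6S,9S,10S)-4,10-dibromo-9-chloro-1,5,5,9-tetramethylspiro[5.5]undec-1-en-3-one (both C4 epimers)
Product: 16 (3S,4S,6S,9S,10S)-4,10-dibromo-9-chloro-1,5,5,9-tetramethylspiro[5.5]undec-1-en-3-ol
Conditions: (3S)-selective ketoreductase, NADP+ (cat.), i-PrOH (10 vol %), triethanolamine buffer pH 8.0, DMSO (5 vol %), 30 °C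
Reagents that add atoms: none
Why: Ketoreductase-catalysed dynamic reductive kinetic resolution, in which the C4 epimers interconvert through the dienol in the amine buffer while the enzyme reduces only the (4S)-epimer on one carbonyl face, so C3 (S) and C4 (S) are both fixed by the enzyme.

Step 13
Reactants: 16 (3S,4S,6S,9S,10S)-4,10-dibromo-9-chloro-1,5,5,9-tetramethylspiro[5.5]undec-1-en-3-ol
Product: 17 (1S,3S,4S,6S,9S,10S)-4,10-dibromo-9-chloro-1,5,5,9-tetramethylspiro[5.5]undecan-3-ol
Conditions: [Ir(cod)(PCy3)(py)]PF6 (10 mol %), H2 (1 atm), CH2Cl2, 23 °C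
Reagents that add atoms: none
Why: Hydroxyl-directed hydrogenation (Crabtree–Stork), in which the iridium bound to the C3 hydroxyl delivers H2 to the same face of the C1=C2 bond, so the C1 methyl ends up trans to that hydroxyl, i.e. (1S).

Step 14
Reactants: 17 (1S,3S,4S,6S,9S,10S)-4,10-dibromo-9-chloro-1,5,5,9-tetramethylspiro[5.5]undecan-3-ol
Product: 18 (1S,4S,6S,9S,10S)-4,10-dibromo-9-chloro-1,5,5,9-tetramethylspiro[5.5]undecan-3-one
Conditions: Dess–Martin periodinane, NaHCO3, CH2Cl2, 0 °C
Reagents that add atoms: none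
Why: Buffered Dess–Martin oxidation removes the directing carbinol centre without enolising the adjacent C4–Br centre, and the ketone is used at once.

Step 15
Reactants: 18 (1S,4S,6S,9S,10S)-4,10-dibromo-9-chloro-1,5,5,9-tetramethylspiro[5.5]undecan-3-one
Product: 19 (1S,3R,4S,6S,9S,10S)-4,10-dibromo-9-chloro-1,5,5,9-tetramethylspiro[5.5]undecan-3-ol
Conditions: (3R)-selective ketoreductase, NADP+ (cat.), i-PrOH (10 vol %), KH2PO4/K2HPO4 buffer pH 6.5, DMSO (5 vol %), 25 °C
Reagents that add atoms: none
Why: Ketoreductase (NADPH-dependent alcohol dehydrogenase) reduction under enzyme control delivers hydride to the C3 carbonyl face that gives the (3R)-carbinol, cis to the C4 bromine and the C1 methyl, at a pH where C4 does not epimerise.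

## Compound list

1 | 2,3-dimethylcyclohex-2-en-1-one | CC1=C(C)C(=O)CCC1 | starting material
2 | trimethyl[(2,3,3-trimethylcyclohex-1-en-1-yl)oxy]silane | CC1=C(O[Si](C)(C)C)CCCC1(C)C | intermediate
3 | 3,3-dimethyl-2-methylidenecyclohexan-1-one | C=C1C(=O)CCCC1(C)C | intermediate
4 | isoprene (2-methylbuta-1,3-diene) | C=CC(C)=C | starting material
5 | (6R)-5,5,9-trimethylspiro[5.5]undec-9-en-1-one | O=C1CCCC(C)(C)[C@]12CCC(C)=CC2 | intermediate
6 | (6R)-5,5,9-trimethylspiro[5.5]undec-9-en-1-ol, both C1 epimers | OC1CCCC(C)(C)[C@]12CCC(C)=CC2 | intermediate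
7 | (6R,9S,10S)-10-bromo-1,9-epoxy-5,5,9-trimethylspiro[5.5]undecane, both C1 epimers | C1(O3)CCCC(C)(C)[C@]12CC[C@@]3(C)[C@@H](Br)C2 | intermediate
8 | (6R,9S,10S)-10-bromo-9-chloro-5,5,9-trimethylspiro[5.5]undecan-1-ol, both C1 epimers | OC1CCCC(C)(C)[C@]12CC[C@](C)(Cl)[C@@H](Br)C2 | intermediate
9 | (6R,9S,10S)-10-bromo-9-chloro-5,5,9-trimethylspiro[5.5]undecan-1-one | O=C1CCCC(C)(C)[C@]12CC[C@](C)(Cl)[C@@H](Br)C2 | intermediate
10 | trimethylsilyl enol ether of 9 (1-silyloxy-1-ene) | C[Si](C)(C)OC1=CCCC(C)(C)[C@]12CC[C@](C)(Cl)[C@@H](Br)C2 | intermediate (not isolated)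
11 | (6R,9S,10S)-10-bromo-9-chloro-5,5,9-trimethylspiro[5.5]undec-2-en-1-one | O=C1C=CCC(C)(C)[C@]12CC[C@](C)(Cl)[C@@H](Br)C2 | intermediate
12 | (6R,9S,10S)-10-bromo-9-chloro-1,5,5,9-tetramethylspiro[5.5]undec-2-en-1-ol, both C1 epimers | CC1(O)C=CCC(C)(C)[C@]12CC[C@](C)(Cl)[C@@H](Br)C2 | intermediate
13 | (6R,9S,10S)-10-bromo-9-chloro-1,5,5,9-tetramethylspiro[5.5]undec-1-en-3-one | CC1=CC(=O)CC(C)(C)[C@]12CC[C@](C)(Cl)[C@@H](Br)C2 | intermediate
14 | dienol trimethylsilyl ether of 13 (3-silyloxy-1,3-diene) | CC1=CC(O[Si](C)(C)C)=CC(C)(C)[C@]12CC[C@](C)(Cl)[C@@H](Br)C2 | intermediate (not isolated)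
15 | (6S,9S,10S)-4,10-dibromo-9-chloro-1,5,5,9-tetramethylspiro[5.5]undec-1-en-3-one, both C4 epimers | CC1=CC(=O)C(Br)C(C)(C)[C@]12CC[C@](C)(Cl)[C@@H](Br)C2 | intermediate
16 | (3S,4S,6S,9S,10S)-4,10-dibromo-9-chloro-1,5,5,9-tetramethylspiro[5.5]undec-1-en-3-ol | CC1=C[C@H](O)[C@@H](Br)C(C)(C)[C@]12CC[C@](C)(Cl)[C@@H](Br)C2 | intermediate
17 | (1S,3S,4S,6S,9S,10S)-4,10-dibromo-9-chloro-1,5,5,9-tetramethylspiro[5.5]undecan-3-ol | C[C@H]1C[C@H](O)[C@@H](Br)C(C)(C)[C@]12CC[C@](C)(Cl)[C@@H](Br)C2 | intermediate
18 | (1S,4S,6S,9S,10S)-4,10-dibromo-9-chloro-1,5,5,9-tetramethylspiro[5.5]undecan-3-one | C[C@H]1CC(=O)[C@@H](Br)C(C)(C)[C@]12CC[C@](C)(Cl)[C@@H](Br)C2 | intermediate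
19 | (1S,3R,4S,6S,9S,10S)-4,10-dibromo-9-chloro-1,5,5,9-tetramethylspiro[5.5]undecan-3-ol; lowest-locant name (2S,3R,5S,6S,8S,9S)-2,8-dibromo-9-chloro-1,1,5,9-tetramethylspiro[5.5]undecan-3-ol | C[C@H]1C[C@@H](O)[C@@H](Br)C(C)(C)[C@]12CC[C@](C)(Cl)[C@@H](Br)C2 | target

## Totals and fallbacks

Total step count: 15. Longest linear sequence: 15 steps (from 1; isoprene 4 is bought).

The three steps most likely to fail:

Step 3 (asymmetric Diels–Alder): enantioselectivity and the para/meta ratio depend on the fit between the acid and this hindered enone. The fallback sets out from 3 and comes back at 5. Copper-catalysed conjugate addition of 2-methylallylmagnesium chloride to 3 (CuBr·SMe2, THF, −78 °C) gives the chloromagnesium enolate F1, which is O-acylated in the same flask with allyl chloroformate to the achiral allyl enol carbonate F2. Palladium-catalysed decarboxylative asymmetric allylic alkylation (Pd2(dba)3, (S)-t-BuPHOX or its antipode, THF, 25 °C) then sets the quaternary centre in (R)-2-allyl-3,3-dimethyl-2-(3-methylbut-3-en-1-yl)cyclohexan-1-one F3. Ring-closing metathesis with the second-generation Grubbs catalyst [RuCl2(=CHPh)(PCy3)(H2IMes)] in CH2Cl2 at 40 °C closes ring B to 5.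

Step 6 (ether-to-chloride exchange): elimination from the tertiary cation or loss of the bromonium ion could compete with chloride capture. The fallback sets out from 5 and comes back at 9. The ring-B alkene of 5 is bromochlorinated directly, without the tether (N-bromosuccinimide, Et4NCl, CH2Cl2, −40 °C; Markovnikov, anti). This gives 9 together with its ring-B diastereomer (6R,9R,10R)-10-bromo-9-chloro-5,5,9-trimethylspiro[5.5]undecan-1-one F4, from which 9 is separated by chromatography or crystallisation. Steps 4, 5 and 7 are then not needed; the price is substrate-controlled, probably modest, facial selectivity.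

Step 12 (dynamic resolution): it needs both fast C4 epimerisation in the buffer and an enzyme that discriminates the C4 epimers. The fallback sets out from 15 and comes back at 16. Both C4 epimers of 15 are reduced without epimerisation by the same (3S)-selective ketoreductase at pH 7. Product 16 is separated by chromatography from the (3S,4R,6S,9S,10S)-4,10-dibromo-9-chloro-1,5,5,9-tetramethylspiro[5.5]undec-1-en-3-ol F5. F5 is returned to 15 by Dess–Martin oxidation, re-equilibrated at C4 (Et3N, CH2Cl2) and resubmitted.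

## Further compounds

F1 | step 3 | chloromagnesium enolate of 3,3-dimethyl-2-(3-methylbut-3-en-1-yl)cyclohexan-1-one | C=C(C)CCC1=C(O[Mg]Cl)CCCC1(C)C
F2 | step 3 | allyl [3,3-dimethyl-2-(3-methylbut-3-en-1-yl)cyclohex-1-en-1-yl] carbonate | C=C(C)CCC1=C(OC(=O)OCC=C)CCCC1(C)C
F3 | step 3 | (R)-2-allyl-3,3-dimethyl-2-(3-methylbut-3-en-1-yl)cyclohexan-1-one | O=C1CCCC(C)(C)[C@@]1(CCC(C)=C)CC=C
F4 | step 6 | (6R,9R,10R)-10-bromo-9-chloro-5,5,9-trimethylspiro[5.5]undecan-1-one | O=C1CCCC(C)(C)[C@]12CC[C@@](C)(Cl)[C@H](Br)C2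
F5 | step 12 | (3S,4R,6S,9S,10S)-4,10-dibromo-9-chloro-1,5,5,9-tetramethylspiro[5.5]undec-1-en-3-ol | CC1=C[C@H](O)[C@H](Br)C(C)(C)[C@]12CC[C@](C)(Cl)[C@@H](Br)C2
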